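**Plan**

1. Cuts: seven aryl O–benzyl bonds (hydrogenolysis last); the C6–CH2 and C8–CH2 bonds (two base-free Negishi couplings on a 6-bromo-8-iodoflavanone); the three CH2–aryl bonds inside the side chain (iterative benzyl–aryl Suzuki couplings); and, in the pyranone, the C3–C4 and C2–H bonds, so that C3 becomes an iodomethyl group on C2 of a benzofuran-3(2H)-one.
2. Enabling feature: C2 carries both the ring oxygen O1 and the phenyl group and lies β to the C4 aryl ketone, so a radical at C2 is benzylic and α-oxygenated. A CH2 radical on C2 of the five-membered furanone (O1, C2, C4, C4a, C8a) can therefore add to C4=O and reopen with 1,2-acyl shift (Dowd–Beckwith), which inserts C3 and gives the six-membered pyranone.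
3. Forward order: benzofuranone → C2 arylation and iodomethylation → ring expansion to the (2S)-flavanone → iodination at C8, bromination at C6 → coupling of the 2-(benzyloxy)benzyl unit at C8 (C–I) and of the separately built four-ring chain at C6 (C–Br) → debenzylation.
4. Stereochemistry: the single stereocentre C2 (S) is created in the ring expansion by enantioselective hydrogen-atom transfer from the flavin of an ene-reductase to the planar C2 radical (racemic precursor, stereoconvergent). Every later step is free of base, so the flavanone cannot racemise through the chalcone.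

Key step: step 3

Assumption: 2-(benzyloxy)benzyl bromide and [4-(benzyloxy)-3-formylphenyl]boronic acid are taken as purchasable catalogue compounds, and the ene-reductase panel, glucose dehydrogenase and NADP+ as commercial or routinely expressed biocatalysts.

**Route**

Step 1
Reactants: 1 4,6-dihydroxybenzofuran-3(2H)-one
Product: 2 4,6-bis(benzyloxy)benzofuran-3(2H)-one
Conditions: BnBr (2.2 equiv), K2CO3, DMF, 25 → 50 °C
Reagents that add atoms: benzyl bromide, BrCc1ccccc1
Why: Williamson ether synthesis, in which both phenols are O-benzylated under carbonate while the less acidic C2 methylene should stay largely untouched.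

Step 2
Reactants: 2 4,6-bis(benzyloxy)benzofuran-3(2H)-one; 3 bromobenzene; 4 diiodomethane
Product: 6 rac-4,6-bis(benzyloxy)-2-(iodomethyl)-2-phenylbenzofuran-3(2H)-one, via 2-phenylbenzofuranone 5 (not isolated)
Conditions: Pd2(dba)3 (1 mol%), XPhos (2.5 mol%), NaOt-Bu (2.2 equiv), PhBr, toluene, 70 °C, Ar; then CH2I2 (4 equiv), THF, 45 °C
Reagents that add atoms: none
Why: Palladium-catalysed ketone α-arylation (Buchwald–Hartwig–Miura type) gives the 2-phenyl ketone as its stabilised enolate, which resists a second arylation and is then C-alkylated by SN2 on CH2I2 (the usual entry to Dowd–Beckwith precursors); the quaternary C2 is formed racemic, which is harmless because step 3 planarises it.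

Step 3
Reactants: 6 rac-4,6-bis(benzyloxy)-2-(iodomethyl)-2-phenylbenzofuran-3(2H)-one
Product: 7 (2S)-5,7-bis(benzyloxy)-2-phenylchroman-4-one
Conditions: flavin-dependent ene-reductase (OYE family, variant picked from a panel), NADP+ (cat.), glucose dehydrogenase, D-glucose, KPi buffer pH 7.5, 15% DMSO, cyan LEDs (ca. 500 nm), N2, 25 °C
Reagents that add atoms: none
Why: Proposed new method: the reduced flavin of the ene-reductase, excited within a charge-transfer complex with the bound iodide, transfers one electron into the C–I bond; the primary radical adds 3-exo-trig to the C3 carbonyl of the benzofuranone and the cyclopropyloxy radical reopens by β-scission of the old C2–C(=O) bond, a Dowd–Beckwith 1,2-acyl shift that inserts the CH2 between C2 and the carbonyl and turns the five-membered furanone into the six-membered pyranone. The closest known reaction types are the tin-hydride Dowd–Beckwith ring expansion of α-halomethyl cyclic ketones and the photoenzymatic reductive radical reactions of alkyl iodides and α-halo carbonyl compounds in ene-reductases, which end with enantioselective hydrogen-atom transfer from the flavin semiquinone. No ring is closed by a separate cyclisation: the only closure is the transient 3-exo-trig cyclopropane, and the pyranone is the enlarged furanone. The new stereocentre C2 is set by the enzyme: the ring-expanded radical is planar, its C4 carbonyl should be held by the active-site hydrogen-bond donors so that C2, the β-carbon, sits over flavin N5–H (the position to which these enzymes natively deliver hydride), and the variant is chosen for delivery to the face that gives (2S); because the quaternary C2 of 6 is planarised, both enantiomers of racemic 6 converge. The step needs acyl shift to win over premature hydrogen transfer to the primary radical and over a 1,2-phenyl (neophyl) shift; 1,2-acyl shifts are known to be about two orders of magnitude faster than neophyl shifts and this one is pulled forward by the doubly stabilised C2 radical, while the competition with early hydrogen transfer is the point to be tested.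

Step 4
Reactants: 7 (2S)-5,7-bis(benzyloxy)-2-phenylchroman-4-one
Product: 8 (2S)-5,7-bis(benzyloxy)-8-iodo-2-phenylchroman-4-one
Conditions: NIS (1.05 equiv), TFA (0.1 equiv), MeCN–CH2Cl2, 0 °C → rt, dark
Reagents that add atoms: N-iodosuccinimide, O=C1CCC(=O)N1I
Why: Electrophilic aromatic iodination, in which C8 (between ring oxygen O1 and one benzyloxy group) is less hindered than C6 (between two benzyloxy groups), in line with the C8 halogenation expected for 5,7-dialkoxyflavonoids; the mild conditions leave C2 untouched.

Step 5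
Reactants: 8 (2S)-5,7-bis(benzyloxy)-8-iodo-2-phenylchroman-4-one
Product: 9 (2S)-5,7-bis(benzyloxy)-6-bromo-8-iodo-2-phenylchroman-4-one
Conditions: NBS (1.05 equiv), MeCN, 0 °C → rt, dark
Reagents that add atoms: N-bromosuccinimide, O=C1CCC(=O)N1Br
Why: Electrophilic aromatic bromination at C6, the only activated ring position left; both halogens are placed before any benzyl unit so that no electron-rich benzyloxyarene competes, and Br versus I later tells the two coupling sites apart.

Step 6
Reactants: 9 (2S)-5,7-bis(benzyloxy)-6-bromo-8-iodo-2-phenylchroman-4-one; 10 2-(benzyloxy)benzyl bromide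
Product: 12 (2S)-5,7-bis(benzyloxy)-8-[2-(benzyloxy)benzyl]-6-bromo-2-phenylchroman-4-one, via 2-(benzyloxy)benzylzinc bromide 11 (not isolated)
Conditions: 10, Zn dust, LiCl, THF, 0 → 25 °C; then 9, Pd(OAc)2 (2 mol%), SPhos (4 mol%), THF, 25 °C
Reagents that add atoms: none
Why: Negishi cross-coupling with a benzylzinc reagent made by direct zinc insertion, in which oxidative addition takes the C8–I bond at room temperature and leaves the hindered C6–Br bond, and the absence of base keeps the flavanone from opening to the chalcone.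

Step 7
Reactants: 13 [4-(benzyloxy)-3-formylphenyl]boronic acid
Product: 14 [4-(benzyloxy)-3-(hydroxymethyl)phenyl]boronic acid
Conditions: NaBH4, THF–MeOH, 0 °C; aq. NH4Cl
Reagents that add atoms: none
Why: Chemoselective borohydride reduction of the aryl aldehyde, which leaves the boronic acid untouched.

Step 8
Reactants: 10 2-(benzyloxy)benzyl bromide; 14 [4-(benzyloxy)-3-(hydroxymethyl)phenyl]boronic acid
Product: 15 [2-(benzyloxy)-5-[2-(benzyloxy)benzyl]phenyl]methanol (two-ring alcohol)
Conditions: Pd(PPh3)4 (3 mol%), K2CO3, DME–H2O, 70 °C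
Reagents that add atoms: none
Why: Suzuki–Miyaura coupling of a benzylic bromide with an arylboronic acid, which places the new CH2 ortho to the benzyloxy group of the first ring and para to that of the second and tolerates the free benzylic alcohol.

Step 9
Reactants: 15 two-ring alcohol
Product: 16 1-(benzyloxy)-2-(bromomethyl)-4-[2-(benzyloxy)benzyl]benzene (two-ring bromide)
Conditions: PBr3 (0.4 equiv), CH2Cl2, 0 °C
Reagents that add atoms: phosphorus tribromide, BrP(Br)Br
Why: Conversion of the benzylic alcohol into the bromide with PBr3 (SN2 on the bromophosphite), with the benzyl ethers stable at 0 °C.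

Step 10
Reactants: 16 two-ring bromide; 14 [4-(benzyloxy)-3-(hydroxymethyl)phenyl]boronic acid
Product: 17 three-ring alcohol (2-(benzyloxy)benzyl alcohol whose C5 carries a 2-(benzyloxy)-5-[2-(benzyloxy)benzyl]benzyl group)
Conditions: Pd(PPh3)4 (3 mol%), K2CO3, DME–H2O, 70 °C
Reagents that add atoms: none
Why: Second benzyl–aryl Suzuki–Miyaura coupling with the same regiochemical logic as step 8.

Step 11
Reactants: 17 three-ring alcohol
Product: 18 three-ring bromide (the benzylic bromide of 17)
Conditions: PBr3 (0.4 equiv), CH2Cl2, 0 °C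
Reagents that add atoms: phosphorus tribromide, BrP(Br)Br
Why: PBr3 bromination of the benzylic alcohol as in step 9.

Step 12
Reactants: 18 three-ring bromide; 14 [4-(benzyloxy)-3-(hydroxymethyl)phenyl]boronic acid
Product: 19 four-ring alcohol (2-(benzyloxy)benzyl alcohol whose C5 carries a 2-(benzyloxy)-5-{2-(benzyloxy)-5-[2-(benzyloxy)benzyl]benzyl}benzyl group)
Conditions: Pd(PPh3)4 (3 mol%), K2CO3, DME–H2O, 70 °C
Reagents that add atoms: none
Why: Third benzyl–aryl Suzuki–Miyaura coupling, which completes the ortho/para-linked four-ring chain.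

Step 13
Reactants: 19 four-ring alcohol
Product: 20 four-ring bromide (the benzylic bromide of 19)
Conditions: PBr3 (0.4 equiv), CH2Cl2, 0 °C
Reagents that add atoms: phosphorus tribromide, BrP(Br)Br
Why: PBr3 bromination as in step 9 gives the benzylic electrophile for zinc insertion.

Step 14
Reactants: 12 (2S)-5,7-bis(benzyloxy)-8-[2-(benzyloxy)benzyl]-6-bromo-2-phenylchroman-4-one; 20 four-ring bromide
Product: 22 hepta-O-benzyl sarmentosumin C, via four-ring benzylzinc bromide 21 (not isolated)
Conditions: 20, Zn dust, LiCl, THF, 0 → 25 °C; then 12, Pd-PEPPSI-IPent (3 mol%), THF–NMP, 50 °C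
Reagents that add atoms: none
Why: Negishi cross-coupling of the di-ortho-alkoxy aryl bromide with the benzylzinc reagent, for which a bulky NHC–palladium catalyst is suited, again base-free so that C2 keeps its configuration.

Step 15
Reactants: 22 hepta-O-benzyl sarmentosumin C
Product: 23 sarmentosumin C
Conditions: H2 (1 atm), 10% Pd/C, EtOAc–MeOH, 25 °C
Reagents that add atoms: none
Why: Hydrogenolysis of the seven benzyl ethers over palladium under neutral conditions, in which the diarylmethane C–C bonds are inert and the reaction is stopped before the benzylic C2–O1 bond is cleaved, so that C2 should stay (S).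

**Compound list**

1 | 4,6-dihydroxybenzofuran-3(2H)-one | O=C1COc2cc(O)cc(O)c12 | starting material
2 | 4,6-bis(benzyloxy)benzofuran-3(2H)-one | O=C1COc2cc(OCc3ccccc3)cc(OCc3ccccc3)c12 | intermediate
3 | bromobenzene | Brc1ccccc1 | starting material
4 | diiodomethane | ICI | starting material
5 | 4,6-bis(benzyloxy)-2-phenylbenzofuran-3(2H)-one (racemic, enolisable) | O=C1C(c2ccccc2)Oc2cc(OCc3ccccc3)cc(OCc3ccccc3)c12 | intermediate
6 | rac-4,6-bis(benzyloxy)-2-(iodomethyl)-2-phenylbenzofuran-3(2H)-one | ICC1(c2ccccc2)Oc2cc(OCc3ccccc3)cc(OCc3ccccc3)c2C1=O | intermediate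
7 | (2S)-5,7-bis(benzyloxy)-2-phenylchroman-4-one | O=C1C[C@@H](c2ccccc2)Oc2cc(OCc3ccccc3)cc(OCc3ccccc3)c12 | intermediate
8 | (2S)-5,7-bis(benzyloxy)-8-iodo-2-phenylchroman-4-one | O=C1C[C@@H](c2ccccc2)Oc2c(I)c(OCc3ccccc3)cc(OCc3ccccc3)c12 | intermediate
9 | (2S)-5,7-bis(benzyloxy)-6-bromo-8-iodo-2-phenylchroman-4-one | O=C1C[C@@H](c2ccccc2)Oc2c(I)c(OCc3ccccc3)c(Br)c(OCc3ccccc3)c12 | intermediate
10 | 2-(benzyloxy)benzyl bromide | BrCc1ccccc1OCc1ccccc1 | starting material
11 | 2-(benzyloxy)benzylzinc bromide | Br[Zn]Cc1ccccc1OCc1ccccc1 | intermediate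
12 | (2S)-5,7-bis(benzyloxy)-8-[2-(benzyloxy)benzyl]-6-bromo-2-phenylchroman-4-one | O=C1C[C@@H](c2ccccc2)Oc2c(Cc3ccccc3OCc3ccccc3)c(OCc3ccccc3)c(Br)c(OCc3ccccc3)c12 | intermediate
13 | [4-(benzyloxy)-3-formylphenyl]boronic acid | O=Cc1cc(B(O)O)ccc1OCc1ccccc1 | starting material
14 | [4-(benzyloxy)-3-(hydroxymethyl)phenyl]boronic acid | OCc1cc(B(O)O)ccc1OCc1ccccc1 | intermediate
15 | [2-(benzyloxy)-5-[2-(benzyloxy)benzyl]phenyl]methanol (two-ring alcohol) | OCc1cc(Cc2ccccc2OCc2ccccc2)ccc1OCc1ccccc1 | intermediate
16 | 1-(benzyloxy)-2-(bromomethyl)-4-[2-(benzyloxy)benzyl]benzene (two-ring bromide) | BrCc1cc(Cc2ccccc2OCc2ccccc2)ccc1OCc1ccccc1 | intermediate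
17 | three-ring alcohol: [2-(benzyloxy)-5-{2-(benzyloxy)-5-[2-(benzyloxy)benzyl]benzyl}phenyl]methanol | OCc1cc(Cc2cc(Cc3ccccc3OCc3ccccc3)ccc2OCc2ccccc2)ccc1OCc1ccccc1 | intermediate
18 | three-ring bromide: benzylic bromide of 17 | BrCc1cc(Cc2cc(Cc3ccccc3OCc3ccccc3)ccc2OCc2ccccc2)ccc1OCc1ccccc1 | intermediate
19 | four-ring alcohol: 17 extended by one more 2-(benzyloxy)-5-substituted benzyl unit, CH2OH ortho to OBn on the last ring | OCc1cc(Cc2cc(Cc3cc(Cc4ccccc4OCc4ccccc4)ccc3OCc3ccccc3)ccc2OCc2ccccc2)ccc1OCc1ccccc1 | intermediate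
20 | four-ring bromide: benzylic bromide of 19 | BrCc1cc(Cc2cc(Cc3cc(Cc4ccccc4OCc4ccccc4)ccc3OCc3ccccc3)ccc2OCc2ccccc2)ccc1OCc1ccccc1 | intermediate
21 | four-ring benzylzinc bromide (zinc reagent of 20) | Br[Zn]Cc1cc(Cc2cc(Cc3cc(Cc4ccccc4OCc4ccccc4)ccc3OCc3ccccc3)ccc2OCc2ccccc2)ccc1OCc1ccccc1 | intermediate
22 | hepta-O-benzyl sarmentosumin C: (2S)-5,7-bis(benzyloxy)-8-[2-(benzyloxy)benzyl]-6-[2-(benzyloxy)-5-{2-(benzyloxy)-5-{2-(benzyloxy)-5-[2-(benzyloxy)benzyl]benzyl}benzyl}benzyl]-2-phenylchroman-4-one | O=C1C[C@@H](c2ccccc2)Oc2c(Cc3ccccc3OCc3ccccc3)c(OCc3ccccc3)c(Cc3cc(Cc4cc(Cc5cc(Cc6ccccc6OCc6ccccc6)ccc5OCc5ccccc5)ccc4OCc4ccccc4)ccc3OCc3ccccc3)c(OCc3ccccc3)c12 | intermediate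
23 | sarmentosumin C: (2S)-5,7-dihydroxy-8-(2-hydroxybenzyl)-6-[2-hydroxy-5-{2-hydroxy-5-[2-hydroxy-5-(2-hydroxybenzyl)benzyl]benzyl}benzyl]-2-phenylchroman-4-one | O=C1C[C@@H](c2ccccc2)Oc2c(Cc3ccccc3O)c(O)c(Cc3cc(Cc4cc(Cc5cc(Cc6ccccc6O)ccc5O)ccc4O)ccc3O)c(O)c21 | target

**Step count and risks**

Total step count: 15. Longest linear sequence: 9 steps (steps 7 to 15, from boronic acid 13).

Steps most likely to fail:

Step 3 (proposed new method). The primary radical may take up hydrogen before the acyl shift, which would give the unrearranged 2-methyl ketone; the final hydrogen transfer may show poor facial selectivity; or the bulky dibenzyl ether may bind poorly in the active site. Fallback with known chemistry, setting out from 6: a conventional tin-hydride Dowd–Beckwith ring expansion (Bu3SnH added slowly, AIBN, benzene, 80 °C) should give racemic 5,7-bis(benzyloxy)-2-phenylchroman-4-one F1. Kinetic resolution by Noyori-type asymmetric transfer hydrogenation (Cp*Rh(TsDPEN)Cl, HCO2H/Et3N, EtOAc, rt, catalyst enantiomer chosen to reduce the (2R)-ketone) should then turn the unwanted enantiomer into (2R,4R)-5,7-bis(benzyloxy)-2-phenylchroman-4-ol F2, which is removed by chromatography. The unreduced (2S)-ketone is compound 7, where the route is rejoined; the cost is at most half of the material.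

Step 2. The ambident benzofuran-3-olate may be alkylated on oxygen instead of carbon, or the benzofuranone may self-condense under the basic arylation conditions. Fallback, setting out from 5: the arylation is stopped at 5, which is isolated under argon. The one-carbon unit is then introduced by a reversible, carbon-selective aldol reaction with aqueous formaldehyde (cat. Et3N, THF, 0 °C) to give 4,6-bis(benzyloxy)-2-(hydroxymethyl)-2-phenylbenzofuran-3(2H)-one F3. Garegg–Samuelsson iodination (PPh3, I2, imidazole, toluene, 80 °C) returns to 6.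

Step 4. Site selectivity may be poor, with iodination at C6 or at both free positions. Fallback, setting out from 7: BCl3 (CH2Cl2, −78 °C) should remove only the chelated 5-O-benzyl group and give (2S)-7-(benzyloxy)-5-hydroxy-2-phenylchroman-4-one F4. The hydrogen-bonded 5-OH then directs NBS to its ortho position C6, giving (2S)-7-(benzyloxy)-6-bromo-5-hydroxy-2-phenylchroman-4-one F5. NIS iodinates the one remaining position to give (2S)-7-(benzyloxy)-6-bromo-5-hydroxy-8-iodo-2-phenylchroman-4-one F6. Base-free O-benzylation of the 5-OH (BnBr, Ag2O, CH2Cl2) returns to 9.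

**Further compounds**

F1 | step 3 | rac-5,7-bis(benzyloxy)-2-phenylchroman-4-one | O=C1CC(c2ccccc2)Oc2cc(OCc3ccccc3)cc(OCc3ccccc3)c12
F2 | step 3 | (2R,4R)-5,7-bis(benzyloxy)-2-phenylchroman-4-ol | O[C@@H]1C[C@H](c2ccccc2)Oc2cc(OCc3ccccc3)cc(OCc3ccccc3)c12
F3 | step 2 | 4,6-bis(benzyloxy)-2-(hydroxymethyl)-2-phenylbenzofuran-3(2H)-one | OCC1(c2ccccc2)Oc2cc(OCc3ccccc3)cc(OCc3ccccc3)c2C1=O
F4 | step 4 | (2S)-7-(benzyloxy)-5-hydroxy-2-phenylchroman-4-one | O=C1C[C@@H](c2ccccc2)Oc2cc(OCc3ccccc3)cc(O)c12
F5 | step 4 | (2S)-7-(benzyloxy)-6-bromo-5-hydroxy-2-phenylchroman-4-one | O=C1C[C@@H](c2ccccc2)Oc2cc(OCc3ccccc3)c(Br)c(O)c12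
F6 | step 4 | (2S)-7-(benzyloxy)-6-bromo-5-hydroxy-8-iodo-2-phenylchroman-4-one | O=C1C[C@@H](c2ccccc2)Oc2c(I)c(OCc3ccccc3)c(Br)c(O)c12
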